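Ring and atom labels: benzofuran numbering; ring A = benzo ring (C3a–C7a), ring B = dihydrofuran, ring C = 4-hydroxyphenyl on C2, ring D = 3,5-dihydroxyphenyl on C3, ring E = 4-hydroxyphenyl of the C4 ethyl chain. The target is the cis-(2S,3R) isomer, the less stable one. Both centres are therefore set kinetically, and the five phenols travel as benzyl ethers that leave last by neutral hydrogenolysis.
Key disconnection: ring B is cut at O1–C7a and C2–C3. This gives 4-(benzyloxy)benzaldehyde and a ring A–CH2–ring D diarylmethane with fluorine on C7a. Forward, a C3 carbanion adds to the C=O group and the alkoxide closes onto a C7–C7a aryne in the same flask.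
Enabling feature: C3 is doubly benzylic (rings A and D) and sits on C3a next to C7a, so the aldehyde oxygen ends up placed for a five-membered closure onto C7a. Ring A is 1,3-dioxygenated (O1 on C7a, O on C6), so C7–H between them is acidic once C7a carries fluorine, and the aryne is polarised for attack at C7a.
Stereocontrol: a temporary (S)-p-tolylsulfinyl group on ring D, ortho to C3, installed by Andersen synthesis and removed with Raney nickel.
Precursor assembly: ring A aryllithium plus ring D aldehyde, ionic reduction, then B-alkyl Suzuki coupling for the ring E chain. Rings A, C, D and E are bought; ring B is the only ring formed (step 8).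

Key step: step 8

Remark: benzofuran locants (C2–C7a) are also used for the open precursors; primed locants refer to ring D.
Assumption: the sense of induction by the sulfinyl group is taken from the lithium chelate model given in step 8; if it proved opposite, the enantiomeric sulfinate ester (from (+)-menthol) would be used in step 7 and nothing else would change.

Step 1
Reactants: 1 3-bromo-5-fluorophenol
Product: 2 1-(benzyloxy)-3-bromo-5-fluorobenzene
Conditions: BnBr, K2CO3, DMF, rt
Reagents that add atoms: benzyl bromide, BrCc1ccccc1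
Why: Williamson ether synthesis on an acidic phenol; the benzyl ether withstands the bases, acids and couplings that follow and is cleaved without acid at the end.

Step 2
Reactants: 2 1-(benzyloxy)-3-bromo-5-fluorobenzene; 3 3,5-bis(benzyloxy)benzaldehyde
Product: 5 [4-(benzyloxy)-2-bromo-6-fluorophenyl][3,5-bis(benzyloxy)phenyl]methanol (racemic), via aryllithium 4 (not isolated)
Conditions: LiN(iPr)2, THF, −78 °C; then 3, −78 °C; H2O
Reagents that add atoms: none
Why: Directed ortho-lithiation takes the proton flanked by fluorine and bromine, the two strongest acidifying neighbours, and the aryllithium adds 1,2 to the non-enolisable aldehyde at −78 °C before it can lose lithium halide; the carbinol centre forms racemic and is erased in step 3.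

Step 3
Reactants: 5 the benzhydrol
Product: 6 5-(benzyloxy)-2-[3,5-bis(benzyloxy)benzyl]-1-bromo-3-fluorobenzene
Conditions: Et3SiH, CF3CO2H, CH2Cl2, 0 °C to rt
Reagents that add atoms: none
Why: Ionic hydrogenation: acid ionises the benzhydrol to a cation stabilised by the para benzyloxy group of ring A and the silane delivers hydride, while aryl halides and benzyl ethers are inert.

Step 4
Reactants: 7 4-(benzyloxy)benzaldehyde
Product: 8 1-(benzyloxy)-4-vinylbenzene
Conditions: Ph3PCH3Br, KOtBu, THF, 0 °C to rt
Reagents that add atoms: methyltriphenylphosphonium bromide, C[P+](c1ccccc1)(c1ccccc1)c1ccccc1.[Br-]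
Why: Wittig methylenation of a non-enolisable aromatic aldehyde.

Step 5
Reactants: 8 1-(benzyloxy)-4-vinylbenzene; 6 the bromo fluoro diarylmethane
Product: 10 5-(benzyloxy)-2-[3,5-bis(benzyloxy)benzyl]-1-fluoro-3-{2-[4-(benzyloxy)phenyl]ethyl}benzene, via alkylborane 9 (not isolated)
Conditions: 8, 9-BBN, THF, rt; then 6, Pd(dppf)Cl2 (cat.), K3PO4, DMF/H2O, 60 °C
Reagents that add atoms: none
Why: Anti-Markovnikov hydroboration followed by B-alkyl Suzuki–Miyaura coupling, in which only the C–Br bond undergoes oxidative addition and the C–F bond needed in step 8 stays.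

Step 6
Reactants: 10 the fluoro diarylmethane
Product: 11 5-(benzyloxy)-2-[3,5-bis(benzyloxy)-2-iodobenzyl]-1-fluoro-3-{2-[4-(benzyloxy)phenyl]ethyl}benzene
Conditions: NIS, CF3CO2H (cat.), MeCN/CH2Cl2, 0 °C, dark
Reagents that add atoms: N-iodosuccinimide, O=C1CCC(=O)N1I
Why: Electrophilic aromatic iodination goes to ring D, the only ring activated by two cooperating alkoxy groups, and to C2' (para to one and ortho to the other benzyloxy group) rather than between the two benzyloxy groups, as is usual for 5-alkylresorcinol diethers.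

Step 7
Reactants: 11 the aryl iodide; 12 (1R,2S,5R)-menthyl (S)-p-toluenesulfinate
Product: 14 5-(benzyloxy)-2-{3,5-bis(benzyloxy)-2-[(S)-p-tolylsulfinyl]benzyl}-1-fluoro-3-{2-[4-(benzyloxy)phenyl]ethyl}benzene, via arylmagnesium chloride 13 (not isolated)
Conditions: i-PrMgCl·LiCl, THF, −20 °C; then 12, −20 °C to rt; H2O
Reagents that add atoms: none
Why: Iodine–magnesium exchange is faster than any attack on C–F or benzylic C–H, and the Andersen sulfoxide synthesis replaces menthoxide with inversion at sulfur, which fixes the (S) configuration of the sulfur stereocentre.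

Step 8
Reactants: 14 the (S)-sulfoxide; 7 4-(benzyloxy)benzaldehyde
Product: 19 (2S,3S)-6-(benzyloxy)-2-[4-(benzyloxy)phenyl]-4-{2-[4-(benzyloxy)phenyl]ethyl}-3-{3,5-bis(benzyloxy)-2-[(S)-p-tolylsulfinyl]phenyl}-2,3-dihydrobenzofuran (cis; C3 is spatially as in the target and reads S only because sulfur raises the rank of ring D), via benzyllithium 15 (not isolated), via lithium alkoxide 16 (not isolated), via aryne 17 (not isolated), via aryllithium 18 (not isolated)
Conditions: LiN(iPr)2 (1.1 equiv), THF, −78 °C; 7 (1.0 equiv), −78 °C; LiN(iPr)2 (1.3 equiv), −78 to −30 °C; H2O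
Reagents that add atoms: none
Why: Proposed new method: the first portion of LiN(iPr)2 takes a C3 proton of 14 to give benzyllithium 15, whose lithium is held by the sulfinyl oxygen, 15 adds to the C=O group of 7 (C3–C2 bond, alkoxide 16), the second portion lithiates C7–H of ring A, which lies between the C7a fluorine and the C6 benzyloxy group, loss of LiF on warming gives the C7–C7a aryne 17, the tethered alkoxide adds to C7a (O1–C7a bond), and water protonates aryllithium 18 at C7. The closest known reaction types are the addition of ortho-sulfinyl benzylic carbanions to aldehydes, the generation of 3-alkoxyarynes from haloanisoles with lithium amides and the cyclisation of aryne-tethered alkoxides to dihydrobenzofurans; their merger into one formal (3+2) annulation of an aldehyde is what is new. Ring B, the only ring formed, closes in the 5-exo-dig mode, and oxygen goes to C7a because the tether reaches no other carbon and because the C6 oxygen next to C7 stabilises the developing carbanion at C7, as in all 3-alkoxyarynes. C3 is controlled by the (S)-sulfinyl group on ring D: its oxygen binds lithium on one face of C3, its p-tolyl group, turned out of the ring plane by the neighbouring C3' benzyloxy group, covers the other face, the bulky ring A points away from sulfur, and the aldehyde takes the place of lithium with retention. C2 is controlled in the same lithium-bridged transition state, where the carbonyl oxygen lies beside the sulfinyl oxygen and ring C points away from ring D, so that O and ring A end up antiperiplanar in 16, which is the relative configuration that closes to the cis ring; this is why the director is placed on ring D and not on ring A. The step needs kinetic control and site-selective deprotonation: the sulfinyl-activated doubly benzylic C3–H is by far the most acidic proton of 14, C7–H is the most acidic one of 16, and ring closure below −30 °C should outrun retro-addition and base-induced opening of ring B.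

Step 9
Reactants: 19 the cis-dihydrobenzofuran sulfoxide
Product: 20 (2S,3R)-6-(benzyloxy)-2-[4-(benzyloxy)phenyl]-4-{2-[4-(benzyloxy)phenyl]ethyl}-3-[3,5-bis(benzyloxy)phenyl]-2,3-dihydrobenzofuran (cis)
Conditions: Raney nickel (washed neutral), THF/EtOH, rt
Reagents that add atoms: none
Why: Reductive desulfurisation with Raney nickel cleaves both C–S bonds of the diaryl sulfoxide under neutral conditions that touch neither C2 nor C3.

Step 10
Reactants: 20 the pentabenzyl ether
Product: 21 (2S,3R)-3-(3,5-dihydroxyphenyl)-2-(4-hydroxyphenyl)-4-[2-(4-hydroxyphenyl)ethyl]-2,3-dihydrobenzofuran-6-ol (target, cis)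
Conditions: H2 (1 atm), Pd/C, EtOAc/MeOH, rt
Reagents that add atoms: none
Why: Catalytic hydrogenolysis of the five O-benzyl groups; the hindered cyclic C2–O1 ether is cleaved far more slowly, and no acid or base is present that could epimerise C2 through ring opening.

Compound list
1 | 3-bromo-5-fluorophenol | Oc1cc(F)cc(Br)c1 | starting material
2 | 1-(benzyloxy)-3-bromo-5-fluorobenzene | Fc1cc(Br)cc(OCc2ccccc2)c1 | intermediate
3 | 3,5-bis(benzyloxy)benzaldehyde | O=Cc1cc(OCc2ccccc2)cc(OCc2ccccc2)c1 | starting material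
4 | [4-(benzyloxy)-2-bromo-6-fluorophenyl]lithium | [Li]c1c(F)cc(OCc2ccccc2)cc1Br | intermediate
5 | [4-(benzyloxy)-2-bromo-6-fluorophenyl][3,5-bis(benzyloxy)phenyl]methanol (racemic) | OC(c1c(F)cc(OCc2ccccc2)cc1Br)c1cc(OCc2ccccc2)cc(OCc2ccccc2)c1 | intermediate
6 | 5-(benzyloxy)-2-[3,5-bis(benzyloxy)benzyl]-1-bromo-3-fluorobenzene | Fc1cc(OCc2ccccc2)cc(Br)c1Cc1cc(OCc2ccccc2)cc(OCc2ccccc2)c1 | intermediate
7 | 4-(benzyloxy)benzaldehyde | O=Cc1ccc(OCc2ccccc2)cc1 | starting material
8 | 1-(benzyloxy)-4-vinylbenzene | C=Cc1ccc(OCc2ccccc2)cc1 | intermediate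
9 | 9-{2-[4-(benzyloxy)phenyl]ethyl}-9-borabicyclo[3.3.1]nonane | C(Cc1ccc(OCc2ccccc2)cc1)B1C2CCCC1CCC2 | intermediate
10 | 5-(benzyloxy)-2-[3,5-bis(benzyloxy)benzyl]-1-fluoro-3-{2-[4-(benzyloxy)phenyl]ethyl}benzene | Fc1cc(OCc2ccccc2)cc(CCc2ccc(OCc3ccccc3)cc2)c1Cc1cc(OCc2ccccc2)cc(OCc2ccccc2)c1 | intermediate
11 | 2'-iodide of 10 (iodine on ring D between the benzylic carbon and a benzyloxy group) | Fc1cc(OCc2ccccc2)cc(CCc2ccc(OCc3ccccc3)cc2)c1Cc1cc(OCc2ccccc2)cc(OCc2ccccc2)c1I | intermediate
12 | (1R,2S,5R)-menthyl (S)-p-toluenesulfinate | C[C@@H]1CC[C@H]([C@@H](C1)O[S@](=O)c2ccc(C)cc2)C(C)C | starting material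
13 | arylmagnesium chloride from 11 (MgCl in place of I) | Fc1cc(OCc2ccccc2)cc(CCc2ccc(OCc3ccccc3)cc2)c1Cc1cc(OCc2ccccc2)cc(OCc2ccccc2)c1[Mg]Cl | intermediate
14 | (S)-p-tolyl sulfoxide (sulfinyl group in place of I of 11) | Fc1cc(OCc2ccccc2)cc(CCc2ccc(OCc3ccccc3)cc2)c1Cc1cc(OCc2ccccc2)cc(OCc2ccccc2)c1[S@@](=O)c1ccc(C)cc1 | intermediate
15 | C3-lithiated 14, lithium on the face of the sulfinyl oxygen | Fc1cc(OCc2ccccc2)cc(CCc2ccc(OCc3ccccc3)cc2)c1[C@@H](c1cc(OCc2ccccc2)cc(OCc2ccccc2)c1[S@@](=O)c1ccc(C)cc1)[Li] | intermediate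
16 | lithium alkoxide from 15 and 7 (C2 and C3 spatially as in 19) | Fc1cc(OCc2ccccc2)cc(CCc2ccc(OCc3ccccc3)cc2)c1[C@@H](c1cc(OCc2ccccc2)cc(OCc2ccccc2)c1[S@@](=O)c1ccc(C)cc1)[C@@H](c1ccc(OCc2ccccc2)cc1)O[Li] | intermediate
17 | C7–C7a aryne derived from 16 | C1#CC(OCc2ccccc2)=CC(CCc2ccc(OCc3ccccc3)cc2)=C1[C@@H](c1cc(OCc2ccccc2)cc(OCc2ccccc2)c1[S@@](=O)c1ccc(C)cc1)[C@@H](c1ccc(OCc2ccccc2)cc1)O[Li] | intermediate
18 | 7-lithio derivative of 19 | c1ccccc1COc1ccc(CCc2cc(OCc4ccccc4)c([Li])c3c2[C@@H](c2cc(OCc4ccccc4)cc(OCc4ccccc4)c2[S@@](=O)c2ccc(C)cc2)[C@@H](c2ccc(OCc4ccccc4)cc2)O3)cc1 | intermediate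
19 | (2S,3S,SS)-cis-dihydrobenzofuran pentabenzyl ether with the p-tolylsulfinyl group on C2' of ring D | c1ccccc1COc1ccc(CCc2cc(OCc4ccccc4)cc3c2[C@@H](c2cc(OCc4ccccc4)cc(OCc4ccccc4)c2[S@@](=O)c2ccc(C)cc2)[C@@H](c2ccc(OCc4ccccc4)cc2)O3)cc1 | intermediate
20 | (2S,3R)-cis-dihydrobenzofuran pentabenzyl ether | c1ccccc1COc1ccc(CCc2cc(OCc4ccccc4)cc3c2[C@@H](c2cc(OCc4ccccc4)cc(OCc4ccccc4)c2)[C@@H](c2ccc(OCc4ccccc4)cc2)O3)cc1 | intermediate
21 | (2S,3R)-3-(3,5-dihydroxyphenyl)-2-(4-hydroxyphenyl)-4-[2-(4-hydroxyphenyl)ethyl]-2,3-dihydrobenzofuran-6-ol | Oc1ccc(CCc2cc(O)cc3c2[C@@H](c2cc(O)cc(O)c2)[C@@H](c2ccc(O)cc2)O3)cc1 | target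

Total step count: 10. Longest linear sequence: 9 (steps 1, 2, 3, 5, 6, 7, 8, 9, 10).

Steps most likely to fail

Step 8 (labelled step).
- What may go wrong:
  - loss of facial or simple diastereoselection in the congested carbonyl addition;
  - reversal of the addition before ring closure;
  - attack of the aryllithium species on the sulfinyl group;
  - base-induced opening of ring B.
- The fallback uses known chemistry, the donor/donor carbene C–H insertion, which is cis-selective for 2,3-diaryl-2,3-dihydrobenzofurans. It sets out from carbinol 5, which Dess–Martin periodinane oxidises to the benzophenone F1. The fluorine, now activated by the ortho carbonyl group, is displaced by the sodium alkoxide of commercial 4-(benzyloxy)benzyl alcohol (NaH, DMF) to give the aryl benzyl ether F2. B-alkyl Suzuki coupling with borane 9 gives the ketone F3, and hydrazine hydrate with AcOH under heating gives the hydrazone F4. MnO2 oxidises this to the diaryldiazomethane F5. Rh2(S-PTAD)4 or its enantiomer, whichever gives the (2S,3R) series, then inserts the carbene carbon C3 into the C2–H bond. The route is rejoined at 20, and steps 6 to 9 fall away.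

Step 2.
- What may go wrong: competing deprotonation between fluorine and the benzyloxy group, or loss of lithium halide from the aryllithium before it meets the aldehyde.
- The fallback fixes the position by electrophilic substitution and uses a magnesium reagent. It sets out from phenol 1. Iodination with NIS para to the hydroxyl group gives 3-bromo-5-fluoro-4-iodophenol F6, and benzylation gives the benzyl ether F7. Iodine–magnesium exchange with i-PrMgCl·LiCl at −40 °C gives the arylmagnesium chloride F8, which is far less prone to halide loss. Its addition to 3 comes back to the route at 5.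

Step 9.
- What may go wrong: hydrogenolysis of the benzylic C2–O1 bond or partial loss of benzyl ethers on the nickel surface.
- The fallback replaces surface hydrogenolysis by sulfoxide–lithium exchange. It sets out from 19. t-BuLi (THF, −78 °C) gives the aryllithium F9, which is protonated in the cold with MeOH. It comes back to the route at 20.

Further compounds
F1 | step 8 | [4-(benzyloxy)-2-bromo-6-fluorophenyl][3,5-bis(benzyloxy)phenyl]methanone | O=C(c1c(F)cc(OCc2ccccc2)cc1Br)c1cc(OCc2ccccc2)cc(OCc2ccccc2)c1
F2 | step 8 | {4-(benzyloxy)-2-[4-(benzyloxy)benzyloxy]-6-bromophenyl}[3,5-bis(benzyloxy)phenyl]methanone | O=C(c1c(Br)cc(OCc2ccccc2)cc1OCc1ccc(OCc2ccccc2)cc1)c1cc(OCc2ccccc2)cc(OCc2ccccc2)c1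
F3 | step 8 | ketone F2 with the 2-[4-(benzyloxy)phenyl]ethyl chain in place of bromine | O=C(c1c(CCc2ccc(OCc3ccccc3)cc2)cc(OCc2ccccc2)cc1OCc1ccc(OCc2ccccc2)cc1)c1cc(OCc2ccccc2)cc(OCc2ccccc2)c1
F4 | step 8 | hydrazone of F3 | NN=C(c1c(CCc2ccc(OCc3ccccc3)cc2)cc(OCc2ccccc2)cc1OCc1ccc(OCc2ccccc2)cc1)c1cc(OCc2ccccc2)cc(OCc2ccccc2)c1
F5 | step 8 | diaryldiazomethane from F4 | [N-]=[N+]=C(c1c(CCc2ccc(OCc3ccccc3)cc2)cc(OCc2ccccc2)cc1OCc1ccc(OCc2ccccc2)cc1)c1cc(OCc2ccccc2)cc(OCc2ccccc2)c1
F6 | step 2 | 3-bromo-5-fluoro-4-iodophenol | Oc1cc(F)c(I)c(Br)c1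
F7 | step 2 | 5-(benzyloxy)-1-bromo-3-fluoro-2-iodobenzene | Fc1cc(OCc2ccccc2)cc(Br)c1I
F8 | step 2 | [4-(benzyloxy)-2-bromo-6-fluorophenyl]magnesium chloride | Fc1cc(OCc2ccccc2)cc(Br)c1[Mg]Cl
F9 | step 9 | 2'-lithio derivative of 20 | c1ccccc1COc1ccc(CCc2cc(OCc4ccccc4)cc3c2[C@@H](c2cc(OCc4ccccc4)cc(OCc4ccccc4)c2[Li])[C@@H](c2ccc(OCc4ccccc4)cc2)O3)cc1
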